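**Plan**

1. Locants (germacranolide numbering): C1–C10 form the ten-membered ring; C2 is the hemiketal carbon, C4 carries =C15H2, C5 is the oxolane CH–O, C6 the lactone CH–O, C8 the tiglate carbon, C10 carries =C14H2, and C11–C13 are the α-methylene lactone.
2. Retrosynthesis: (i) the C2–OH (hydration of a C2=C3 enol ether); (ii) C3–C4 and O–C5 together, with a CO2 link restored between C3 and the C5 oxygen, which opens the oxolane and the ten-membered ring to an eleven-membered propargylic β-keto lactone; (iii) the lactone C–O bond (acylketene from a dioxinone); (iv) the tiglate; (v) C7–C8 (zinc Barbier: bromobutenolide + aldehyde); (vi) C7=C11 (RCM), C5–C6 (alkoxyallylboration), C1–C10 (Negishi).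
3. Enabling feature: the oxolane O–C2–C3–C4(=C15H2)–C5 is the imprint of a ketone enolate (O–C2=C3) joined to a propargyl unit (C15≡C4–C5–O) carbon-to-centre and oxygen-to-terminus. C3 and the C5 oxygen are 1,3-related across that ring, so a carboxyl on C3 can be esterified by O5; this ester is leaving group, tether and enolate source, and leaves as CO2.
4. Forward order: open-chain syn-diol monoether → butenolide → trans α-methylene-γ-lactone → eleven-membered β-keto lactone → ten-membered carbocycle and oxolane in one ring-contracting step → hemiketal.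
5. Stereochemistry: C5 and C6 from the reagent-controlled (Z)-γ-alkoxyallylboration; C7 and C8 from C6 in the Barbier step (attack anti to the C6 substituent, closed chair transition state); C5 passes the key step with net retention; C2 is dictated by the bridge.

Key step: step 16

Remark on the chemistry: of the two C2 epimers only the one with C1 and C6 cis on the oxolane can be spanned by the six-carbon bridge, so the hemiketal centre is taken to form under thermodynamic control.

**Route**

Step 1
Reactants: 1 allyl alcohol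
Product: 2 allyl methoxymethyl ether
Conditions: MOMCl, i-Pr2NEt, CH2Cl2, 0 °C → rt
Reagents that add atoms: chloromethyl methyl ether, COCCl
Why: O-alkylation of a primary alcohol with an α-chloro ether under amine base (MOM protection) is routine and creates no stereocentre.

Step 2
Reactants: 2 allyl methoxymethyl ether; 3 3-(trimethylsilyl)prop-2-ynal
Product: 7 (3S,4S)-3-(methoxymethoxy)-6-(trimethylsilyl)hex-1-en-5-yn-4-ol, via allyllithium 4 (not isolated), via allylborane 5 (not isolated), via borinate 6 (not isolated)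
Conditions: s-BuLi, THF, −78 °C; (+)-Ipc2BOMe (from (−)-α-pinene); BF3·OEt2; 3, −78 °C → rt; H2NCH2CH2OH, rt
Reagents that add atoms: none
Why: Brown asymmetric γ-alkoxyallylboration, in which the chelated (Z)-allyl anion gives the (Z)-γ-alkoxyallylborane, the closed chair transition state sets the two C–O bonds syn (C5/C6) and the isopinocampheyl groups from (−)-α-pinene select the aldehyde face that should give the (3S,4S) isomer.

Step 3
Reactants: 7 (3S,4S)-3-(methoxymethoxy)-6-(trimethylsilyl)hex-1-en-5-yn-4-ol
Product: 8 (3S,4S)-4-[tert-butyl(diphenyl)silyloxy]-3-(methoxymethoxy)-6-(trimethylsilyl)hex-1-en-5-yne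
Conditions: TBDPSCl, imidazole, DMAP (cat.), DMF, rt
Reagents that add atoms: tert-butyl(chloro)diphenylsilane, CC(C)(C)[Si](Cl)(c1ccccc1)c1ccccc1
Why: silylation of the propargylic alcohol with a group that survives the Lewis-acidic acetal cleavage, the metathesis and the Barbier step, with no change at the stereocentres.

Step 4
Reactants: 8 (3S,4S)-4-[tert-butyl(diphenyl)silyloxy]-3-(methoxymethoxy)-6-(trimethylsilyl)hex-1-en-5-yne
Product: 9 (3S,4S)-4-[tert-butyl(diphenyl)silyloxy]-6-(trimethylsilyl)hex-1-en-5-yn-3-ol
Conditions: ZnBr2, n-PrSH, CH2Cl2, 0 °C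
Reagents that add atoms: none
Why: thiol-assisted Lewis-acid cleavage of the MOM acetal, which attacks the acetal carbon and should therefore leave the silyl ether, the silylalkyne and both stereocentres untouched.

Step 5
Reactants: 9 (3S,4S)-4-[tert-butyl(diphenyl)silyloxy]-6-(trimethylsilyl)hex-1-en-5-yn-3-ol; 10 2-(bromomethyl)acrylic acid
Product: 11 (3S,4S)-4-[tert-butyl(diphenyl)silyloxy]-6-(trimethylsilyl)hex-1-en-5-yn-3-yl 2-(bromomethyl)prop-2-enoate
Conditions: DCC, DMAP (5 mol %), CH2Cl2, 0 °C
Reagents that add atoms: none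
Why: Steglich esterification forms the acyl C–O bond with retention at the carbinol, and the low DMAP loading and temperature limit attack of the amine on the allylic bromide.

Step 6
Reactants: 11 (3S,4S)-4-[tert-butyl(diphenyl)silyloxy]-6-(trimethylsilyl)hex-1-en-5-yn-3-yl 2-(bromomethyl)prop-2-enoate
Product: 12 (5S)-3-(bromomethyl)-5-[(1S)-1-[tert-butyl(diphenyl)silyloxy]-3-(trimethylsilyl)prop-2-yn-1-yl]furan-2(5H)-one
Conditions: second-generation Grubbs catalyst RuCl2(=CHPh)(PCy3)(SIMes) (5 mol %), CH2Cl2 (5 mM), 40 °C
Reagents that add atoms: none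
Why: ring-closing metathesis of an acrylate-type ester of an allylic alcohol closes the butenolide (C7=C11) with loss of ethene, while the silyl-capped alkyne stays out of enyne metathesis.

Step 7
Reactants: 13 3-bromobut-3-en-1-ol
Product: 14 [(3-bromobut-3-en-1-yl)oxy](tert-butyl)dimethylsilane
Conditions: TBSCl, imidazole, CH2Cl2, rt
Reagents that add atoms: tert-butyl(chloro)dimethylsilane, CC(C)(C)[Si](C)(C)Cl
Why: routine silylation that masks the hydroxyl before halogen–lithium exchange.

Step 8
Reactants: 15 2,2,6-trimethyl-4H-1,3-dioxin-4-one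
Product: 17 6-(chloromethyl)-2,2-dimethyl-4H-1,3-dioxin-4-one, via lithium dienolate 16 (not isolated)
Conditions: LDA, THF, −78 °C; C2Cl6, −78 → −40 °C
Reagents that add atoms: hexachloroethane, ClC(Cl)(Cl)C(Cl)(Cl)Cl
Why: the vinylogous (γ) lithium enolate of the dioxinone is chlorinated at its exocyclic carbon by a positive-chlorine donor, a standard γ-functionalisation of this heterocycle.

Step 9
Reactants: 14 [(3-bromobut-3-en-1-yl)oxy](tert-butyl)dimethylsilane; 17 6-(chloromethyl)-2,2-dimethyl-4H-1,3-dioxin-4-one
Product: 20 6-[4-(tert-butyldimethylsilyloxy)-2-methylidenebutyl]-2,2-dimethyl-4H-1,3-dioxin-4-one, via vinyllithium 18 (not isolated), via vinylzinc chloride 19 (not isolated)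
Conditions: t-BuLi (2.1 equiv), Et2O, −78 °C; ZnCl2, THF, −78 → 0 °C; 17, Pd(PPh3)4 (5 mol %), THF, rt
Reagents that add atoms: none
Why: Negishi coupling of an alkenylzinc with an allylic chloride forms the C1–C10 sp3–sp2 bond at the less hindered allyl terminus, and the organozinc should tolerate the dioxinone carbonyl.

Step 10
Reactants: 20 6-[4-(tert-butyldimethylsilyloxy)-2-methylidenebutyl]-2,2-dimethyl-4H-1,3-dioxin-4-one
Product: 21 6-(4-hydroxy-2-methylidenebutyl)-2,2-dimethyl-4H-1,3-dioxin-4-one
Conditions: HF·pyridine, pyridine, THF, 0 °C → rt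
Reagents that add atoms: none
Why: buffered fluoride cleavage of a primary silyl ether under conditions that should leave the dioxinone intact.

Step 11
Reactants: 21 6-(4-hydroxy-2-methylidenebutyl)-2,2-dimethyl-4H-1,3-dioxin-4-one
Product: 22 4-(2,2-dimethyl-4-oxo-4H-1,3-dioxin-6-yl)-3-methylidenebutanal
Conditions: Dess–Martin periodinane, NaHCO3, CH2Cl2, 0 °C; used at once
Reagents that add atoms: none
Why: Dess–Martin oxidation under buffered, non-basic conditions should give the β,γ-unsaturated aldehyde without migration of the double bond into conjugation.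

Step 12
Reactants: 12 (5S)-3-(bromomethyl)-5-[(1S)-1-[tert-butyl(diphenyl)silyloxy]-3-(trimethylsilyl)prop-2-yn-1-yl]furan-2(5H)-one; 22 4-(2,2-dimethyl-4-oxo-4H-1,3-dioxin-6-yl)-3-methylidenebutanal
Product: 24 (4R,5S)-5-[(1S)-1-[tert-butyl(diphenyl)silyloxy]-3-(trimethylsilyl)prop-2-yn-1-yl]-4-[(1S)-4-(2,2-dimethyl-4-oxo-4H-1,3-dioxin-6-yl)-1-hydroxy-3-methylidenebutyl]-3-methylideneoxolan-2-one, via allylzinc bromide 23 (not isolated)
Conditions: Zn dust, THF/sat. aq. NH4Cl (5:1), 0 °C → rt
Reagents that add atoms: none
Why: zinc Barbier allylation in which the allylzinc reacts at its γ-carbon C7 on the ring face anti to the C6 substituent (trans lactone), and the ring-locked E-type geometry in a closed chair transition state with the aldehyde chain equatorial should set C8 as (S).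

Step 13
Reactants: 24 Barbier alcohol (C8–OH); 25 tiglic acid
Product: 27 (1S)-1-{(2S,3R)-2-[(1S)-1-[tert-butyl(diphenyl)silyloxy]-3-(trimethylsilyl)prop-2-yn-1-yl]-4-methylidene-5-oxooxolan-3-yl}-4-(2,2-dimethyl-4-oxo-4H-1,3-dioxin-6-yl)-3-methylidenebutyl (2E)-2-methylbut-2-enoate, via mixed anhydride 26 (not isolated)
Conditions: 2,4,6-trichlorobenzoyl chloride, Et3N, THF, rt; then 24, DMAP, toluene, rt
Reagents that add atoms: none
Why: Yamaguchi esterification acylates the hindered C8 alcohol with retention, and doing so promptly should forestall translactonisation of the free 8-hydroxy 6,12-lactone to the 8,12-lactone.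

Step 14
Reactants: 27 silyl-protected tiglate
Product: 28 (1S)-4-(2,2-dimethyl-4-oxo-4H-1,3-dioxin-6-yl)-1-{(2S,3R)-2-[(1S)-1-hydroxyprop-2-yn-1-yl]-4-methylidene-5-oxooxolan-3-yl}-3-methylidenebutyl (2E)-2-methylbut-2-enoate
Conditions: TBAF, AcOH (1:1), THF, 0 °C → rt
Reagents that add atoms: none
Why: acetic-acid-buffered fluoride should cleave both the O–Si and the C(sp)–Si bond while sparing the α-methylene lactone, the tiglate and the dioxinone.

Step 15
Reactants: 28 hydroxy alkynyl dioxinone
Product: 30 eleven-membered β-keto lactone (ring C5–O–C(=O)–C3H2–C2(=O)–C1H2–C10(=CH2)–C9H2–C8(O-tigloyl)–C7–C6, ethynyl at C5, trans α-methylene-γ-lactone on C6/C7; 5S,6S,7R,8S), via acylketene 29 (not isolated)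
Conditions: toluene, 110 °C, slow addition, final 0.5 mM
Reagents that add atoms: none
Why: thermal retro-[4+2] of the dioxinone releases acetone and an acylketene that is captured by the C5 hydroxyl (acylketene macrolactonisation), a neutral, fast capture suited to medium rings, with retention at C5.

Step 16
Reactants: 30 eleven-membered β-keto lactone
Product: 31 anhydro form of the target (2,5-epoxygermacra-2,4(15),10(14),11(13)-tetraen-12,6-olide 8-tiglate, enol ether C2=C3)
Conditions: Pd2(dba)3·CHCl3 (5 mol %), dppe (12 mol %), THF (2 mM), 50 °C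
Reagents that add atoms: none
Why: Proposed new method: zerovalent palladium ionises the propargylic C5–O ester bond of 30 with inversion to an η3-propargyl/allenyl divalent palladium β-keto carboxylate ion pair, the soft C3 carbon (of the carboxylate, or of the enolate left after loss of CO2) adds to the central carbon C4, proton transfer from C3–H to C15 gives a 2-substituted π-allyl palladium, and decarboxylation sets the C2 enolate free toward C3, whose oxygen then closes on C5. The closest known reaction types are the palladium-catalysed annulation of propargylic carbonates with β-keto esters to 4-methylene-4,5-dihydrofurans and the decarboxylative Tsuji–Trost allylation of allyl β-keto esters; their merger in an intramolecular, ring-contracting sense on a macrolactone is what is new. The ten-membered carbocycle closes by ring contraction of the eleven-membered lactone (C3 takes the place of the O–C(=O) link inside the ion pair, so no free chain end has to find its partner), and the oxolane closes by O-allylation of the π-allyl at its inner terminus C5, a 5-exo-type substitution in which palladium leaves outside the ring. The only new stereocentre, C5, is controlled by double inversion (ionisation anti to the carboxylate, oxygen attack anti to palladium), that is net retention of the (S) centre set in step 2, reinforced by the fact that only a cis 2,5-bridge can span the ten-membered ring. The step needs attack at the centre of the propargyl unit (secured by the bidentate phosphine and the soft, doubly activated C3), C3 and not C1 as nucleophile (secured by the carboxyl that sits on C3 and leaves as CO2) and O-closure on C5 and not C15 (closure on C15 would give a 1,3-bridged bicycle with two bridgehead alkenes). No external base is present, so the α-methylene lactone, the tiglate and the two 1,1-disubstituted alkenes should not be drawn into enolate chemistry.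

Step 17
Reactants: 31 anhydro form of the target
Product: 32 target hemiketal, (2S,5S,6S,7R,8S)-2-hydroxy-2,5-epoxygermacra-4(15),10(14),11(13)-trien-12,6-olide 8-[(2E)-2-methylbut-2-enoate]
Conditions: PPTS (10 mol %), THF/H2O (5:1), rt
Reagents that add atoms: water, O
Why: acid-catalysed hydration of the enol ether by kinetic α-protonation at C3 and capture of the C2 oxocarbenium ion by water, with the C2 configuration fixed by the bridge (C1 and C6 cis on the oxolane).

**Compound list**

1 | allyl alcohol | C=CCO | starting material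
2 | allyl methoxymethyl ether | C=CCOCOC | intermediate
3 | 3-(trimethylsilyl)prop-2-ynal | C[Si](C)(C)C#CC=O | starting material
4 | (Z)-3-(methoxymethoxy)allyllithium | [Li]C/C=C\OCOC | intermediate (not isolated)
5 | B-[(Z)-3-(methoxymethoxy)allyl]diisopinocampheylborane (Ipc from (−)-α-pinene) | COCO/C=C\CB([C@H]1C[C@H]2C[C@@H]([C@@H]1C)C2(C)C)[C@H]1C[C@H]2C[C@@H]([C@@H]1C)C2(C)C | intermediate (not isolated)
6 | diisopinocampheylborinate of alcohol 7 | C=C[C@H](OCOC)[C@@H](OB([C@H]1C[C@H]2C[C@@H]([C@@H]1C)C2(C)C)[C@H]1C[C@H]2C[C@@H]([C@@H]1C)C2(C)C)C#C[Si](C)(C)C | intermediate (not isolated)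
7 | (3S,4S)-3-(methoxymethoxy)-6-(trimethylsilyl)hex-1-en-5-yn-4-ol | C=C[C@H](OCOC)[C@@H](O)C#C[Si](C)(C)C | intermediate
8 | (3S,4S)-4-[tert-butyl(diphenyl)silyloxy]-3-(methoxymethoxy)-6-(trimethylsilyl)hex-1-en-5-yne | C=C[C@H](OCOC)[C@@H](O[Si](c1ccccc1)(c1ccccc1)C(C)(C)C)C#C[Si](C)(C)C | intermediate
9 | (3S,4S)-4-[tert-butyl(diphenyl)silyloxy]-6-(trimethylsilyl)hex-1-en-5-yn-3-ol | C=C[C@H](O)[C@@H](O[Si](c1ccccc1)(c1ccccc1)C(C)(C)C)C#C[Si](C)(C)C | intermediate
10 | 2-(bromomethyl)acrylic acid | OC(=O)C(=C)CBr | starting material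
11 | (3S,4S)-4-[tert-butyl(diphenyl)silyloxy]-6-(trimethylsilyl)hex-1-en-5-yn-3-yl 2-(bromomethyl)prop-2-enoate | C=C[C@H](OC(=O)C(=C)CBr)[C@@H](O[Si](c1ccccc1)(c1ccccc1)C(C)(C)C)C#C[Si](C)(C)C | intermediate
12 | (5S)-3-(bromomethyl)-5-[(1S)-1-[tert-butyl(diphenyl)silyloxy]-3-(trimethylsilyl)prop-2-yn-1-yl]furan-2(5H)-one | O=C1O[C@@H](C=C1CBr)[C@@H](O[Si](c1ccccc1)(c1ccccc1)C(C)(C)C)C#C[Si](C)(C)C | intermediate
13 | 3-bromobut-3-en-1-ol | C=C(Br)CCO | starting material
14 | [(3-bromobut-3-en-1-yl)oxy](tert-butyl)dimethylsilane | C=C(Br)CCO[Si](C)(C)C(C)(C)C | intermediate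
15 | 2,2,6-trimethyl-4H-1,3-dioxin-4-one | CC1=CC(=O)OC(C)(C)O1 | starting material
16 | lithium dienolate of 15 | [Li+].C=C1C=C([O-])OC(C)(C)O1 | intermediate (not isolated)
17 | 6-(chloromethyl)-2,2-dimethyl-4H-1,3-dioxin-4-one | ClCC1=CC(=O)OC(C)(C)O1 | intermediate
18 | [4-(tert-butyldimethylsilyloxy)but-1-en-2-yl]lithium | [Li]C(=C)CCO[Si](C)(C)C(C)(C)C | intermediate (not isolated)
19 | [4-(tert-butyldimethylsilyloxy)but-1-en-2-yl]zinc chloride | Cl[Zn]C(=C)CCO[Si](C)(C)C(C)(C)C | intermediate (not isolated)
20 | 6-[4-(tert-butyldimethylsilyloxy)-2-methylidenebutyl]-2,2-dimethyl-4H-1,3-dioxin-4-one | C=C(CCO[Si](C)(C)C(C)(C)C)CC1=CC(=O)OC(C)(C)O1 | intermediate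
21 | 6-(4-hydroxy-2-methylidenebutyl)-2,2-dimethyl-4H-1,3-dioxin-4-one | C=C(CCO)CC1=CC(=O)OC(C)(C)O1 | intermediate
22 | 4-(2,2-dimethyl-4-oxo-4H-1,3-dioxin-6-yl)-3-methylidenebutanal | C=C(CC=O)CC1=CC(=O)OC(C)(C)O1 | intermediate
23 | allylzinc bromide from 12 | O=C1O[C@@H](C=C1C[Zn]Br)[C@@H](O[Si](c1ccccc1)(c1ccccc1)C(C)(C)C)C#C[Si](C)(C)C | intermediate (not isolated)
24 | Barbier alcohol: trans α-methylene-γ-lactone with (1S)-1-hydroxy-3-methylidene-4-(dioxinonyl)butyl at C7 and the silylated propargyl carbinol at C6 | CC1(C)OC(CC(=C)C[C@H](O)[C@H]2C(=C)C(=O)O[C@@H]2[C@@H](O[Si](c2ccccc2)(c2ccccc2)C(C)(C)C)C#C[Si](C)(C)C)=CC(=O)O1 | intermediate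
25 | tiglic acid, (2E)-2-methylbut-2-enoic acid | OC(=O)/C(C)=C/C | starting material
26 | tiglic 2,4,6-trichlorobenzoic anhydride | O=C(OC(=O)/C(C)=C/C)c1c(Cl)cc(Cl)cc1Cl | intermediate (not isolated)
27 | C8 tiglate of 24 | CC1(C)OC(CC(=C)C[C@H](OC(=O)/C(C)=C/C)[C@H]2C(=C)C(=O)O[C@@H]2[C@@H](O[Si](c2ccccc2)(c2ccccc2)C(C)(C)C)C#C[Si](C)(C)C)=CC(=O)O1 | intermediate
28 | desilylated tiglate (free C5–OH, terminal alkyne, dioxinone) | CC1(C)OC(CC(=C)C[C@H](OC(=O)/C(C)=C/C)[C@H]2C(=C)C(=O)O[C@@H]2[C@@H](O)C#C)=CC(=O)O1 | intermediate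
29 | acylketene from 28 | O=C=CC(=O)CC(=C)C[C@H](OC(=O)/C(C)=C/C)[C@H]1C(=C)C(=O)O[C@@H]1[C@@H](O)C#C | intermediate (not isolated)
30 | eleven-membered propargylic β-keto lactone | C#C[C@@H]1OC(=O)CC(=O)CC(=C)C[C@H](OC(=O)/C(C)=C/C)[C@H]2C(=C)C(=O)O[C@H]12 | intermediate
31 | anhydro form of the target (bridgehead enol ether C2=C3) | C=C1C[C@H](OC(=O)/C(C)=C/C)[C@H]2C(=C)C(=O)O[C@@H]2[C@H]2OC(C1)=CC2=C | intermediate
32 | CNP0307443.2 | C=C1C[C@H](OC(=O)/C(C)=C/C)[C@H]2C(=C)C(=O)O[C@@H]2[C@H]2O[C@@](O)(C1)CC2=C | target

**Step count and risks**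

Total step count: 17. Longest linear sequence: 12 (steps 1–6 and 12–17).

Steps most likely to fail:

1. Step 16 (proposed method). The carbon nucleophile may attack a terminus of the propargyl unit instead of its centre (allenyl or propargyl ketones). The π-allyl intermediate may exchange faces through its CH2 terminus and erode the C5 configuration, close on C15, or lose a β-hydride. The 1,1-disubstituted alkene next to the ketone may migrate into conjugation. Fallback with known chemistry, setting out from 30 and returning at 31: the two bonds are made in two operations. A gold-catalysed Conia-ene reaction (Ph3PAuCl/AgOTf, CH2Cl2, rt) lets the enol carbon C3 of the β-keto ester add 5-exo-dig to the terminal alkyne. This should give the bridged α-acyl-β-methylene-γ-lactone F1, with the C3–C4 bond and the ten-membered ring formed and C5 untouched. F1 is an allylic β-keto ester, so Pd(PPh3)4 in THF should ionise its C5–O bond and release CO2. The enolate oxygen then closes on C5 (carbon attack would require a cyclopropane), giving 31.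

2. Step 15. Intermolecular capture of the acylketene (dimers, oligomers) or its decay may outrun closure of the strained eleven-membered ring. Fallback, setting out from 12 and 22 and returning at 30: the ring is closed through C7–C8 instead of the ester bond. Compound 12 is desilylated at oxygen (HF·pyridine) to the bromolactone alcohol F2. Slow addition of 22 to F2 in toluene at 110 °C gives, by intermolecular acylketene capture, the β-keto ester F3. Zinc in THF/aqueous NH4Cl at high dilution closes the ring by intramolecular Barbier allylation to the macrocyclic alcohol F4. Steglich esterification with 25 gives the macrocyclic tiglate F5. Catalytic AgNO3 in acetone/water removes the alkynyl silyl group and gives 30.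

3. Step 12. Simple diastereoselection at C8 may be poor or reversed if an open transition state competes. Attack through the α-carbon, or 1,4-elimination of the allylzinc with opening of the lactone, may also intervene. Fallback, setting out from 12 and 22 and returning at 27: the C8-epimeric alcohol F6 is carried on and esterified with 25 under Mitsunobu conditions (PPh3, DIAD, toluene, 0 °C). This inverts C8 and gives 27 directly, so both epimers converge.

**Further compounds**

F1 | step 16 | bridged α-acyl-β-methylene-γ-lactone (Conia-ene product of 30; C3 configuration not defined) | C=C1C[C@H](OC(=O)/C(C)=C/C)[C@H]2C(=C)C(=O)O[C@@H]2[C@H]2OC(=O)C(C(=O)C1)C2=C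
F2 | step 15 | (5S)-3-(bromomethyl)-5-[(1S)-1-hydroxy-3-(trimethylsilyl)prop-2-yn-1-yl]furan-2(5H)-one | O=C1O[C@@H](C=C1CBr)[C@@H](O)C#C[Si](C)(C)C
F3 | step 15 | (1S)-1-[(2S)-4-(bromomethyl)-5-oxo-2,5-dihydrofuran-2-yl]-3-(trimethylsilyl)prop-2-yn-1-yl 5-methylidene-3,7-dioxoheptanoate | O=C1O[C@@H](C=C1CBr)[C@@H](OC(=O)CC(=O)CC(=C)CC=O)C#C[Si](C)(C)C
F4 | step 15 | eleven-membered β-keto lactone with free C8–OH and silylalkyne | C[Si](C)(C)C#C[C@@H]1OC(=O)CC(=O)CC(=C)C[C@H](O)[C@H]2C(=C)C(=O)O[C@H]12
F5 | step 15 | C8 tiglate of F4 | C[Si](C)(C)C#C[C@@H]1OC(=O)CC(=O)CC(=C)C[C@H](OC(=O)/C(C)=C/C)[C@H]2C(=C)C(=O)O[C@H]12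
F6 | step 12 | C8 epimer of 24 | CC1(C)OC(CC(=C)C[C@@H](O)[C@H]2C(=C)C(=O)O[C@@H]2[C@@H](O[Si](c2ccccc2)(c2ccccc2)C(C)(C)C)C#C[Si](C)(C)C)=CC(=O)O1
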